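**Retrosynthetic overview**
1. The last bond made is C15–O, by allylic C–H hydroxylation of the C4 methyl group. The O14 acetate and O8 methacrylate go on just before it, and no protecting groups are used.
2. The ten-membered carbocycle is closed by RCM at C4=C5 of an acyclic epoxy diol. The oxirane comes from Sharpless epoxidation of the C14 allylic alcohol.
3. C7–C8 is formed by a Zn-Barbier union of a 3-(bromomethyl)butenolide with a C8 lactol, and C6 relays its configuration to C7 and C8.
4. The strategic bond is C6–O, set enantioselectively by Ir-catalysed allylic hydroxylation of sorbyl carbonate (new); esterification and RCM then give the butenolide. The lactol comes from propargyl alcohol by carbomagnesiation and Negishi coupling.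
5. Ring order: lactone (step 4), then oxirane (step 8), then ten-membered carbocycle (step 9).

Assumptions: germacrane numbering (C1–C15) is used for positions. In step 2 the ligand antipode is the one that gives the 3S alcohol (both antipodes are sold).

**Step 1**
Reactants: 1 (2E,4E)-hexa-2,4-dien-1-ol (sorbyl alcohol)
Product: 2 (2E,4E)-hexa-2,4-dien-1-yl methyl carbonate
Conditions: ClCO2Me, pyridine, CH2Cl2, 0 °C
Reagents that add atoms: methyl chloroformate COC(=O)Cl
Why: O-acylation of a primary alcohol (carbonate formation) installs the leaving group for π-allyl chemistry, and no stereocentre is involved.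

**Step 2**
Reactants: 2 (2E,4E)-hexa-2,4-dien-1-yl methyl carbonate
Product: 4 (3S,4E)-hexa-1,4-dien-3-ol, via allyl hydrogen carbonate 3 (not isolated)
Conditions: [Ir(dbcot)Cl]2 (2 mol %), Feringa-type phosphoramidite L* (4 mol %), TBD (8 mol %), KHCO3 (2 equiv), THF–H2O 9:1, 25 °C
Reagents that add atoms: potassium hydrogen carbonate [K+].OC([O-])=O
Why: Proposed new method: the cyclometalated Ir–phosphoramidite ionises the linear dienyl carbonate to a syn η3-(1-propenylallyl)iridium cation, and bicarbonate attacks outer-sphere at the substituted terminus C3 (charge stabilised by the propenyl group as by aryl in cinnamyl systems) on the face fixed by the ligand, which forms the C6–O bond and sets C6; monoester 3 then loses CO2, so C–O formation is irreversible and the weakly basic medium cannot re-ionise the skipped dienol to the conjugated isomer; the closest known reaction types are Ir-catalysed allylic hydroxylation of mono-ene carbonates with bicarbonate and Ir-catalysed C3-selective amination or alkylation of 2,4-dienyl carbonates, and what is new is an oxygen nucleophile on a 2,4-dienyl carbonate giving an enantioenriched bis-allylic alcohol.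

**Step 3**
Reactants: 4 (3S,4E)-hexa-1,4-dien-3-ol; 5 2-(bromomethyl)prop-2-enoic acid
Product: 6 (3S,4E)-hexa-1,4-dien-3-yl 2-(bromomethyl)prop-2-enoate
Conditions: DCC, DMAP (5 mol %), CH2Cl2, 0 °C
Reagents that add atoms: none
Why: Steglich esterification is near neutral, so the acid-labile bis-allylic C–O bond, the allylic bromide and the C6 configuration all survive.

**Step 4**
Reactants: 6 (3S,4E)-hexa-1,4-dien-3-yl 2-(bromomethyl)prop-2-enoate
Product: 7 (5R)-3-(bromomethyl)-5-[(E)-prop-1-en-1-yl]furan-2(5H)-one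
Conditions: Hoveyda–Grubbs II (3 mol %), 1,4-benzoquinone (10 mol %), CH2Cl2 (0.02 M), 40 °C
Reagents that add atoms: none
Why: In this ring-closing metathesis Ru loads on the terminal vinyl and closes the five-membered ring on the acrylate C=CH2; the slower internal propenyl group is kept as the later RCM handle and C6 is untouched (any 5-vinyl by-product is a different, separable compound).

**Step 5**
Reactants: 8 prop-2-yn-1-ol; 9 (1,3-dioxolan-2-ylmethyl)magnesium bromide
Product: 11 (Z)-2-(1,3-dioxolan-2-ylmethyl)-3-iodoprop-2-en-1-ol, via vinylmagnesium chelate 10 (not isolated)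
Conditions: 9 (2.5 equiv), CuI (10 mol %), THF, −10 → 23 °C; then I2, −40 → 0 °C
Reagents that add atoms: iodine II
Why: Cu-catalysed hydroxyl-directed anti-carbomagnesiation of propargyl alcohol puts the alkyl group on C10 and Mg on C1 cis to CH2O (five-membered chelate), and iodinolysis with retention fixes the C1=C10 geometry (C14 cis to the future C2).

**Step 6**
Reactants: 12 4-bromo-2-methylbut-1-ene; 11 (Z)-2-(1,3-dioxolan-2-ylmethyl)-3-iodoprop-2-en-1-ol
Product: 14 (Z)-2-(1,3-dioxolan-2-ylmethyl)-6-methylhepta-2,6-dien-1-ol, via homoallylzinc bromide 13 (not isolated)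
Conditions: 12 (2.2 equiv), Zn, LiCl, THF, 40 °C; then 11, Pd(OAc)2 (2 mol %), SPhos (4 mol %), 23 °C
Reagents that add atoms: none
Why: Negishi sp2–sp3 coupling of a homoallylzinc halide with an alkenyl iodide proceeds with retention of alkene geometry and tolerates the free alcohol and the acetal.

**Step 7**
Reactants: 14 (Z)-2-(1,3-dioxolan-2-ylmethyl)-6-methylhepta-2,6-dien-1-ol; 7 (5R)-3-(bromomethyl)-5-[(E)-prop-1-en-1-yl]furan-2(5H)-one
Product: 17 (4R,5R)-4-[(1S,3Z)-1-hydroxy-3-(hydroxymethyl)-7-methylocta-3,7-dien-1-yl]-3-methylidene-5-[(E)-prop-1-en-1-yl]oxolan-2-one, via lactol 15 (not isolated), via allylzinc bromide 16 (not isolated)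
Conditions: TsOH·H2O (10 mol %), THF–H2O 4:1, 40 °C; then sat. aq NH4Cl, 7 (1.3 equiv), Zn dust, 0 → 23 °C, one pot
Reagents that add atoms: water O
Why: Acetal hydrolysis is trapped by the C14 hydroxyl as a five-membered lactol, which masks the β,γ-unsaturated aldehyde; the Zn-Barbier SE2′ allylation then bonds C7 anti to the C6 propenyl group (6,7-trans) through a Zimmerman–Traxler chair in which the ring-locked E-type allyl unit gives the 7,8-anti (8S) alcohol and the α-methylene lactone.

**Step 8**
Reactants: 17 Barbier diol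
Product: 18 (4R,5R)-4-{(1S)-1-hydroxy-2-[(2S,3R)-2-(hydroxymethyl)-3-(3-methylbut-3-en-1-yl)oxiran-2-yl]ethyl}-3-methylidene-5-[(E)-prop-1-en-1-yl]oxolan-2-one
Conditions: Ti(OiPr)4 (20 mol %), L-(+)-DIPT (24 mol %), TBHP (decane), 4 Å MS, CH2Cl2, −20 °C
Reagents that add atoms: tert-butyl hydroperoxide CC(C)(C)OO
Why: Katsuki–Sharpless asymmetric epoxidation touches only the allylic-alcohol alkene, and L-(+)-tartrate delivers oxygen to the face that gives the S centre at the carbinol-bearing carbon, so C10 (S) and C1 (R) are set by the reagent as the trans epoxide; the minor diastereomer is removable.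

**Step 9**
Reactants: 18 acyclic epoxy diol
Product: 19 (1R,6R,7R,8S,10S)-1,10-epoxy-8,14-dihydroxygermacra-4Z,11(13)-dien-12,6-olide (C4=C5 ring-cis)
Conditions: Grubbs II (2 × 7.5 mol %), 1,4-benzoquinone (20 mol %), toluene (1 mM), 90 °C, Ar sparge
Reagents that add atoms: none
Why: Ring-closing metathesis between the propenyl group and the isopropenyl group closes the ten-membered ring as the less strained ring-cis trisubstituted alkene; the C1=C10 alkene is already masked as the epoxide, so six-ring closure onto C10 is impossible, and the methacrylate is not yet present, so seven-ring closure is excluded.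

**Step 10**
Reactants: 19 macrocyclic epoxy diol
Product: 21 (1R,6R,7R,8S,10S)-14-acetoxy-1,10-epoxy-8-methacryloyloxygermacra-4Z,11(13)-dien-12,6-olide, via 14-monoacetate 20 (not isolated)
Conditions: Ac2O (1.1 equiv), Et3N, DMAP (2 mol %), CH2Cl2, −40 °C; then methacrylic anhydride (3 equiv), DMAP (0.5 equiv), 23 °C
Reagents that add atoms: acetic anhydride CC(=O)OC(C)=O; methacrylic anhydride C=C(C)C(=O)OC(=O)C(C)=C
Why: Sequential DMAP-catalysed acyl transfer acetylates the primary C14 hydroxyl well before the hindered secondary C8 hydroxyl, which is then forced with methacrylic anhydride; epoxide, lactone and all stereocentres are untouched.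

**Step 11**
Reactants: 21 15-deoxy diester
Product: 22 target, (1R,6R,7R,8S,10S)-14-acetoxy-1,10-epoxy-15-hydroxy-8-methacryloyloxygermacra-4,11(13)-dien-12,6-olide (C4=C5 ring-cis, CH2OH trans to C6)
Conditions: SeO2 (30 mol %), TBHP (3 equiv), CH2Cl2, 23–40 °C
Reagents that add atoms: selenium dioxide O=[Se]=O (oxygen carrier); tert-butyl hydroperoxide CC(C)(C)OO
Why: In the Sharpless SeO2/TBHP allylic hydroxylation (ene reaction, then [2,3]-sigmatropic shift) the only electron-rich alkene left is C4=C5; the methyl group cis to H5 reacts, and the [2,3] shift places CH2OH trans to C6 whatever the geometry of the precursor, while the acrylates and the epoxide are inert, as in related epoxy-germacranolide oxidations.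

**Compound list**
1 | (2E,4E)-hexa-2,4-dien-1-ol | C/C=C/C=C/CO | starting material
2 | (2E,4E)-hexa-2,4-dien-1-yl methyl carbonate | C/C=C/C=C/COC(=O)OC | intermediate
3 | (3S,4E)-hexa-1,4-dien-3-yl hydrogen carbonate | C/C=C/[C@@H](OC(=O)O)C=C | intermediate
4 | (3S,4E)-hexa-1,4-dien-3-ol | C/C=C/[C@@H](O)C=C | intermediate
5 | 2-(bromomethyl)prop-2-enoic acid | C=C(CBr)C(=O)O | starting material
6 | (3S,4E)-hexa-1,4-dien-3-yl 2-(bromomethyl)prop-2-enoate | C/C=C/[C@@H](OC(=O)C(=C)CBr)C=C | intermediate
7 | (5R)-3-(bromomethyl)-5-[(E)-prop-1-en-1-yl]furan-2(5H)-one | C/C=C/[C@H]1OC(=O)C(CBr)=C1 | intermediate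
8 | prop-2-yn-1-ol | C#CCO | starting material
9 | (1,3-dioxolan-2-ylmethyl)magnesium bromide | Br[Mg]CC1OCCO1 | starting material
10 | (Z)-vinylmagnesium bromide alkoxide (chelate) from 8 and 9 | Br[Mg]/C=C(\CO[Mg]Br)CC1OCCO1 | intermediate
11 | (Z)-2-(1,3-dioxolan-2-ylmethyl)-3-iodoprop-2-en-1-ol | I/C=C(\CO)CC1OCCO1 | intermediate
12 | 4-bromo-2-methylbut-1-ene | C=C(C)CCBr | starting material
13 | (3-methylbut-3-en-1-yl)zinc bromide | C=C(C)CC[Zn]Br | intermediate
14 | (Z)-2-(1,3-dioxolan-2-ylmethyl)-6-methylhepta-2,6-dien-1-ol | C=C(C)CC/C=C(\CO)CC1OCCO1 | intermediate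
15 | (Z)-4-(4-methylpent-4-en-1-ylidene)oxolan-2-ol (anomers) | OC1C/C(=C/CCC(C)=C)CO1 | intermediate
16 | {[(5R)-2-oxo-5-[(E)-prop-1-en-1-yl]-2,5-dihydrofuran-3-yl]methyl}zinc bromide | C/C=C/[C@H]1OC(=O)C(C[Zn]Br)=C1 | intermediate
17 | (4R,5R)-4-[(1S,3Z)-1-hydroxy-3-(hydroxymethyl)-7-methylocta-3,7-dien-1-yl]-3-methylidene-5-[(E)-prop-1-en-1-yl]oxolan-2-one | O[C@@H](C/C(CO)=C/CCC(C)=C)[C@H]1C(=C)C(=O)O[C@@H]1/C=C/C | intermediate
18 | (4R,5R)-4-{(1S)-1-hydroxy-2-[(2S,3R)-2-(hydroxymethyl)-3-(3-methylbut-3-en-1-yl)oxiran-2-yl]ethyl}-3-methylidene-5-[(E)-prop-1-en-1-yl]oxolan-2-one | O[C@@H](C[C@@]2(CO)O[C@@H]2CCC(C)=C)[C@H]1C(=C)C(=O)O[C@@H]1/C=C/C | intermediate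
19 | (1R,6R,7R,8S,10S)-1,10-epoxy-8,14-dihydroxygermacra-4Z,11(13)-dien-12,6-olide | O[C@H]1C[C@@]2(CO)O[C@@H]2CC/C(C)=C\[C@H]2OC(=O)C(=C)[C@H]12 | intermediate
20 | 14-O-acetyl derivative of 19 | O[C@H]1C[C@@]2(COC(C)=O)O[C@@H]2CC/C(C)=C\[C@H]2OC(=O)C(=C)[C@H]12 | intermediate
21 | 14-O-acetyl-8-O-methacryloyl derivative of 19 | C=C(C)C(=O)O[C@H]1C[C@@]2(COC(C)=O)O[C@@H]2CC/C(C)=C\[C@H]2OC(=O)C(=C)[C@H]12 | intermediate
22 | CNP0306006.2 | C=C(C)C(=O)O[C@H]1C[C@@]2(COC(C)=O)O[C@@H]2CC/C(CO)=C\[C@H]2OC(=O)C(=C)[C@H]12 | target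

**Totals:** 11 steps in all. The longest linear sequence is 9 steps (steps 1–4, then 7–11).

**Steps most likely to fail**

Step 2 (the new reaction). Bicarbonate may attack C1 or C5 of the dienyl–iridium species, or the ee may be modest. The fallback uses known chemistry, sets out from 1 and comes back at 4. Katsuki–Sharpless epoxidation of 1 (Ti(OiPr)4, D-(−)-DIPT, TBHP, −20 °C) gives [(2R,3R)-3-[(E)-prop-1-en-1-yl]oxiran-2-yl]methanol F1, so the C6–O bond is now made by the epoxidation. Iodination (I2, PPh3, imidazole) then gives (2S,3R)-2-(iodomethyl)-3-[(E)-prop-1-en-1-yl]oxirane F2. Reductive ring opening with zinc dust in ethanol unveils the terminal vinyl group and delivers 4 with the C–O bond intact. This costs one step more.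

Step 5. The β,β-dialkoxy Grignard 9 may add too slowly, and the acid unmasking in step 7 risks furan formation. The fallback sets out from 8 and comes back at 15 without any acid. Allylmagnesium bromide with CuI adds to 8 to give the (Z)-2-allylvinylmagnesium bromide alkoxide F3, which is quenched with iodine to (Z)-2-(iodomethylidene)pent-4-en-1-ol F4. Lemieux–Johnson cleavage (cat. OsO4, NaIO4, 2,6-lutidine) takes only the terminal alkene and gives (Z)-4-(iodomethylidene)oxolan-2-ol F5. Negishi coupling of F5 with 13 gives lactol 15, which enters the Barbier half of step 7.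

Step 9. Ring strain may divert the RCM to oligomers. The fallback swaps the order of bond formation so that the ring is closed by the Barbier reaction; it sets out from 14 and 7 and comes back at 19.
- Cross-metathesis of 7 with excess 14 (Hoveyda–Grubbs II) gives, after separation of the Z isomer, (5R)-3-(bromomethyl)-5-[(1Z,5Z)-7-(1,3-dioxolan-2-yl)-6-(hydroxymethyl)-2-methylhepta-1,5-dien-1-yl]furan-2(5H)-one F6.
- Mild hydrolysis converts F6 to the bromomethyl butenolide lactol F7.
- Slow addition of F7 to Zn in THF/aq NH4Cl at 1 mM passes through the tethered allylzinc bromide lactol F8, which closes C7–C8 to (6R,7R,8S)-8,14-dihydroxygermacra-1(10),4,11(13)-trien-12,6-olide (1(10) ring-trans, 4,5 ring-cis) F9.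
- Sharpless epoxidation of F9 with L-(+)-DIPT gives 19.

**Further compounds**
F1 | step 2 | [(2R,3R)-3-[(E)-prop-1-en-1-yl]oxiran-2-yl]methanol | C/C=C/[C@H]1O[C@@H]1CO
F2 | step 2 | (2S,3R)-2-(iodomethyl)-3-[(E)-prop-1-en-1-yl]oxirane | C/C=C/[C@H]1O[C@@H]1CI
F3 | step 5 | (Z)-2-allylvinylmagnesium bromide alkoxide | Br[Mg]/C=C(\CO[Mg]Br)CC=C
F4 | step 5 | (Z)-2-(iodomethylidene)pent-4-en-1-ol | I/C=C(\CO)CC=C
F5 | step 5 | (Z)-4-(iodomethylidene)oxolan-2-ol | OC1C/C(=C/I)CO1
F6 | step 9 | (5R)-3-(bromomethyl)-5-[(1Z,5Z)-7-(1,3-dioxolan-2-yl)-6-(hydroxymethyl)-2-methylhepta-1,5-dien-1-yl]furan-2(5H)-one | OC/C(CC2OCCO2)=C\CC/C(C)=C\[C@H]1OC(=O)C(CBr)=C1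
F7 | step 9 | bromomethyl butenolide lactol | OC2C/C(=C/CC/C(C)=C\[C@H]1OC(=O)C(CBr)=C1)CO2
F8 | step 9 | tethered allylzinc bromide lactol | OC2C/C(=C/CC/C(C)=C\[C@H]1OC(=O)C(C[Zn]Br)=C1)CO2
F9 | step 9 | (6R,7R,8S)-8,14-dihydroxygermacra-1(10),4,11(13)-trien-12,6-olide | O[C@H]1C/C(CO)=C/CC/C(C)=C\[C@H]2OC(=O)C(=C)[C@H]12
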